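**Retrosynthetic overview**
- Feature: ring B (b1 O-aryl, b2 H, b3 H, b4 chain, b5 OH, b6 OMe) is the para-bridged arene of the 15-membered diaryl ether ring, and its b5 phenol between the b6 OMe and the b4 alkyl chain is the signature of a dienylketene 6π electrocyclization.
- Juglanin A ⇒ aryl vinylogous ester 16 of a 4-chloro-2-methoxycyclobutenone carrying the keto (E)-alkenylstannane chain: bond b4–b5 by 4π opening/6π closure, bond b2–b3 by intramolecular Stille coupling.
- 16 ⇒ phenol stannane 8 + 3,4-dichloro-2-methoxycyclobutenone 15 (C3–O bond by addition–elimination).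
- 8 ⇒ Weinreb amide of the ring A acid + silylated hexynyl Grignard reagent, then desilylation and hydrostannation; 15 ⇒ dimethyl squarate via a monoketal.
- Ring order: ring A is bought, the 15-membered ring closes first (at the cyclobutenone stage), ring B is formed last in the same flask.

Key step: step 10

Remark: aryloxy is a weaker donor and a better leaving group than methoxy, so methoxy-to-aryloxy exchange at C3 is uphill and hydride reduction of a mixed aryl methyl squarate should leave the carbonyl next to the aryloxy carbon (wrong ring B isomer); the aryloxy group is therefore introduced by addition–elimination on a 3-chlorocyclobutenone whose enol position is fixed by a ketal. The chlorinated carbon of 15 and 16 is racemic, which is without consequence because it becomes sp2.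

Step 1
Reactants: 1 3-(3-hydroxy-4-methoxyphenyl)propanoic acid
Product: 2 3-(3-hydroxy-4-methoxyphenyl)-N-methoxy-N-methylpropanamide
Conditions: MeNH(OMe)·HCl, EDC·HCl, HOBt (cat.), i-Pr2NEt, CH2Cl2, 0 °C to rt
Reagents that add atoms: N,O-dimethylhydroxylamine hydrochloride (CNOC.Cl)
Why: Carbodiimide amide coupling gives the Weinreb amide, the amine outcompeting the weakly nucleophilic guaiacol-type phenol for the activated ester so that the phenol needs no protection.

Step 2
Reactants: 3 6-chloro-1-hexyne
Product: 4 (6-chlorohex-1-yn-1-yl)trimethylsilane
Conditions: n-BuLi, THF, −78 °C; TMSCl, −78 °C to rt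
Reagents that add atoms: chlorotrimethylsilane (C[Si](C)(C)Cl)
Why: Deprotonation of the terminal alkyne and C-silylation of the lithium acetylide masks the acidic C–H that would quench the Grignard reagent of step 3, the primary chloride being inert to the acetylide at low temperature.

Step 3
Reactants: 4 (6-chlorohex-1-yn-1-yl)trimethylsilane; 2 3-(3-hydroxy-4-methoxyphenyl)-N-methoxy-N-methylpropanamide
Product: 6 1-(3-hydroxy-4-methoxyphenyl)-9-(trimethylsilyl)non-8-yn-3-one, via alkylmagnesium chloride 5 (not isolated)
Conditions: 4, Mg, I2 (cat.), THF, reflux; 2 pretreated with i-PrMgCl (1 equiv), THF, −40 °C; combine, −40 °C to rt; aq. NH4Cl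
Reagents that add atoms: none
Why: Weinreb ketone synthesis, in which the phenol is first turned into its magnesium phenoxide by the hindered base i-PrMgCl and the primary Grignard reagent then adds only once because the chelated tetrahedral intermediate survives until work-up.

Step 4
Reactants: 6 1-(3-hydroxy-4-methoxyphenyl)-9-(trimethylsilyl)non-8-yn-3-one
Product: 7 1-(3-hydroxy-4-methoxyphenyl)non-8-yn-3-one
Conditions: K2CO3, MeOH, rt
Reagents that add atoms: none
Why: Base-mediated methanolysis of the alkynyl C–Si bond (protodesilylation) leaves the ketone and the phenol untouched.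

Step 5
Reactants: 7 1-(3-hydroxy-4-methoxyphenyl)non-8-yn-3-one
Product: 8 (E)-1-(3-hydroxy-4-methoxyphenyl)-9-(tributylstannyl)non-8-en-3-one
Conditions: Bu3SnH (1.3 equiv), AIBN (cat.), toluene, 85 °C
Reagents that add atoms: tributyltin hydride (CCCC[SnH](CCCC)CCCC)
Why: Radical hydrostannation places tin only on the terminal carbon, and reversible addition of stannyl radicals equilibrates the alkene towards the E isomer, whose geometry is in any case erased when ring B aromatizes in step 10.

Step 6
Reactants: 9 dimethyl squarate
Product: 12 3,4,4-trimethoxycyclobut-2-en-1-one, via hydroxycyclobutenone 10 (not isolated), via trifluoroacetate 11 (not isolated)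
Conditions: LiAlH(O-t-Bu)3, THF, −78 °C; TFAA, −78 °C; MeOH, pyridine, −78 °C to 0 °C
Reagents that add atoms: methanol (CO)
Why: Hydride 1,2-reduction of one squarate carbonyl and acylation of the alkoxide let the trifluoroacetate ionize to a methoxy-stabilized oxocyclobutenyl cation that methanol captures at the methoxy-bearing terminus, the known allylic-transposition route from squarate 1,2-adducts to cyclobutenedione monoketals.

Step 7
Reactants: 12 3,4,4-trimethoxycyclobut-2-en-1-one
Product: 14 3-chloro-4,4-dimethoxycyclobut-2-en-1-one, via sodium enolate 13 (not isolated)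
Conditions: NaOH (1.0 equiv), THF–H2O, 0 °C; evaporate to dryness; (COCl)2, DMF (cat.), CH2Cl2, 0 °C
Reagents that add atoms: sodium hydroxide ([Na+].[OH-]); oxalyl chloride (O=C(Cl)C(Cl)=O)
Why: Saponification of the vinylogous ester by addition–elimination at C3 gives a vinylogous carboxylate with two equivalent oxygens and a single enol position (fixed by the quaternary ketal carbon), which oxalyl chloride converts into one vinylogous acid chloride as in the preparation of 3-chloroenones from 1,3-diones.

Step 8
Reactants: 14 3-chloro-4,4-dimethoxycyclobut-2-en-1-one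
Product: 15 3,4-dichloro-2-methoxycyclobut-2-en-1-one (racemic)
Conditions: AcCl (1.2 equiv), ZnCl2 (cat.), CH2Cl2, 0 °C to rt
Reagents that add atoms: acetyl chloride (CC(Cl)=O)
Why: Lewis-acid-catalysed exchange of a ketal methoxy group for chloride with acetyl chloride passes through the oxocyclobutenyl cation, and chloride return at the hydrogen-bearing terminus should give the conjugated allylic chloride with the enol ether intact, as in the conversion of unsaturated acetals into 3-halo enol ethers.

Step 9
Reactants: 8 (E)-1-(3-hydroxy-4-methoxyphenyl)-9-(tributylstannyl)non-8-en-3-one; 15 3,4-dichloro-2-methoxycyclobut-2-en-1-one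
Product: 16 (E)-1-[3-(4-chloro-2-methoxy-3-oxocyclobut-1-enyloxy)-4-methoxyphenyl]-9-(tributylstannyl)non-8-en-3-one (racemic at the chlorinated carbon)
Conditions: 15 (1.2 equiv), i-Pr2NEt, CH2Cl2, −40 °C to 0 °C, slow addition of 8
Reagents that add atoms: none
Why: Addition–elimination of the phenol at C3 of the vinylogous acid chloride should outrun SN2 displacement of the C4 chloride, because attack at C3 relieves strain at a cyclobutene sp2 carbon whereas backside attack on a cyclobutyl carbon is slow, and the hindered amine removes HCl before it can protodestannylate the alkenylstannane.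

Step 10
Reactants: 16 (E)-1-[3-(4-chloro-2-methoxy-3-oxocyclobut-1-enyloxy)-4-methoxyphenyl]-9-(tributylstannyl)non-8-en-3-one
Product: 20 juglanin A, via macrocyclic alkenylcyclobutenone 17 (not isolated), via dienylketene 18 (not isolated), via cyclohexadienone 19 (not isolated)
Conditions: Pd2(dba)3 (10 mol %), tri(2-furyl)phosphine (40 mol %), 1,4-dioxane, 16 added over 12 h to 1 mM, 50 °C; then 100 °C
Reagents that add atoms: none
Why: Zerovalent palladium adds oxidatively to the allylic C4–Cl bond, the oxocyclobutenyl palladium chloride transmetalates with the tethered alkenylstannane, and reductive elimination at the hydrogen-bearing terminus forms bond b2–b3, closing the 15-membered ring end-to-end as the 4-alkenylcyclobutenone 17 under high dilution. Heating opens 17 by conrotatory 4π ring opening to the dienylketene 18, 6π electrocyclization joins the ketene carbon to the chain-bearing alkene carbon (bond b4–b5) to build ring B as cyclohexadienone 19, and enolization gives the phenol. The closest known reaction is the intermolecular Stille coupling of 4-chlorocyclobutenones with alkenylstannanes followed by thermal ring expansion to phenols, run here in the intramolecular, macrocyclizing mode. No stereocenter survives, since the chlorinated carbon of 16 and the sp3 carbons of 17 and 19 all become sp2 and the alkene geometry is lost on aromatization. The step needs coupling at C4 and not at the methoxy-bearing allyl terminus C2, which the lower substitution of C4 should secure, and it needs the alkenyl group to rotate inward on ring opening, which follows because the opening is reversible and only the inward isomer can cyclize. The strain of the para bridge is paid for by aromatization, after the still unstrained 15-membered ring has been closed.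

**Compound list**
1 | 3-(3-hydroxy-4-methoxyphenyl)propanoic acid | COc1ccc(CCC(=O)O)cc1O | starting material
2 | 3-(3-hydroxy-4-methoxyphenyl)-N-methoxy-N-methylpropanamide | COc1ccc(CCC(=O)N(C)OC)cc1O | intermediate
3 | 6-chloro-1-hexyne | ClCCCCC#C | starting material
4 | (6-chlorohex-1-yn-1-yl)trimethylsilane | C[Si](C)(C)C#CCCCCCl | intermediate
5 | [6-(trimethylsilyl)hex-5-yn-1-yl]magnesium chloride (not isolated) | C[Si](C)(C)C#CCCCC[Mg]Cl | intermediate
6 | 1-(3-hydroxy-4-methoxyphenyl)-9-(trimethylsilyl)non-8-yn-3-one | COc1ccc(CCC(=O)CCCCC#C[Si](C)(C)C)cc1O | intermediate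
7 | 1-(3-hydroxy-4-methoxyphenyl)non-8-yn-3-one | COc1ccc(CCC(=O)CCCCC#C)cc1O | intermediate
8 | (E)-1-(3-hydroxy-4-methoxyphenyl)-9-(tributylstannyl)non-8-en-3-one | COc1ccc(CCC(=O)CCCC/C=C/[Sn](CCCC)(CCCC)CCCC)cc1O | intermediate
9 | dimethyl squarate (3,4-dimethoxycyclobut-3-ene-1,2-dione) | COC1=C(OC)C(=O)C1=O | starting material
10 | 4-hydroxy-2,3-dimethoxycyclobut-2-en-1-one, racemic, present as its aluminium alkoxide (not isolated) | COC1=C(OC)C(=O)C1O | intermediate
11 | 2,3-dimethoxy-4-oxocyclobut-2-en-1-yl trifluoroacetate, racemic (not isolated) | COC1=C(OC)C(=O)C1OC(=O)C(F)(F)F | intermediate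
12 | 3,4,4-trimethoxycyclobut-2-en-1-one | COC1=CC(=O)C1(OC)OC | intermediate
13 | sodium 4,4-dimethoxy-3-oxocyclobut-1-en-1-olate (not isolated) | [Na+].[O-]C1=CC(=O)C1(OC)OC | intermediate
14 | 3-chloro-4,4-dimethoxycyclobut-2-en-1-one | ClC1=CC(=O)C1(OC)OC | intermediate
15 | 3,4-dichloro-2-methoxycyclobut-2-en-1-one, racemic | COC1=C(Cl)C(Cl)C1=O | intermediate
16 | (E)-1-[3-(4-chloro-2-methoxy-3-oxocyclobut-1-enyloxy)-4-methoxyphenyl]-9-(tributylstannyl)non-8-en-3-one, racemic at the chlorinated carbon | COc1ccc(CCC(=O)CCCC/C=C/[Sn](CCCC)(CCCC)CCCC)cc1OC1=C(OC)C(=O)C1Cl | intermediate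
17 | macrocyclic 4-alkenylcyclobutenone: 15-membered ring in which C4 of the 2-methoxy-3-aryloxycyclobutenone is bonded to the former tin-bearing carbon of the E-alkene, racemic at C4 (not isolated) | COc1ccc2cc1OC1=C(OC)C(=O)C1/C=C/CCCCC(=O)CC2 | intermediate
18 | macrocyclic dienylketene from ring opening of 17, aryloxy oxygen and alkenyl group trans on the new C3=C4 bond, chain alkene E (not isolated) | COc1ccc2cc1O/C(C(OC)=C=O)=C/C=C/CCCCC(=O)CC2 | intermediate
19 | cyclohexa-2,4-dienone tautomer of juglanin A, sp3 carbon b4 bearing H and the chain, racemic (not isolated) | COc1ccc2cc1OC1=C(OC)C(=O)C(CCCCC(=O)CC2)C=C1 | intermediate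
20 | juglanin A | COc1ccc2cc1Oc1ccc(c(O)c1OC)CCCCC(=O)CC2 | target

**Totals**
Total step count: 10. Longest linear sequence: 6 steps (steps 1, 3, 4, 5, 9, 10; the squarate branch, steps 6 to 10, is 5 steps).

**Steps most likely to fail**

Step 10. At the dilution needed for ring closure, transmetalation within the tether may be slower than decay of the oxocyclobutenyl palladium intermediate (loss of chloromethane, reduction) or than intermolecular coupling, so that oligomers form instead of 17. The fallback sets out from 2 and 15 and returns to the route at 20; it runs the benzannulation intermolecularly and closes the macrocycle afterwards in the chain. Amide 2 and 15 (i-Pr2NEt, CH2Cl2) should give the aryl vinylogous ester chloride F1. Stille coupling and thermal ring expansion of F1 with (E)-tributyl(hexa-1,5-dien-1-yl)stannane F2 (from hex-1-en-5-yne, Bu3SnH, AIBN), under the catalyst of step 10 at ordinary concentration, should give the open-chain diaryl ether F3, whose ring B already carries b5 OH, b6 OMe and a but-3-enyl group at b4. Excess vinylmagnesium bromide converts the Weinreb amide into the vinyl ketone F4. Ring-closing metathesis with the second-generation Grubbs catalyst at high dilution closes the macrocyclic enone F5, and hydrogenation of its C=C bond (H2, Pd/C) gives 20.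

Step 9. The phenoxide may displace the C4 chloride by SN2 or react twice, and an unfavourable position of the chloride delivered by step 8 would add solvolysis at a chloro ether carbon. The fallback sets out from 8 and 14 and returns to the route at 16. Phenol 8 is first joined to ketal 14, which has C3 as its only electrophilic carbon (i-Pr2NEt, CH2Cl2), to give the aryloxy ketal F6. The ketal is then ionized under base-buffered conditions (TMSOTf, 2,4,6-collidine, CH2Cl2, −40 °C) and the collidinium adduct is opened with Bu4NCl, chloride entering at the hydrogen-bearing allyl terminus to give 16; any silyl enol ether formed at the chain ketone is cleaved on aqueous work-up. This detour needs neither 15 nor step 8.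

Step 6. Acylation of the aluminium alkoxide may be incomplete, or methanol may add at the hydrogen-bearing terminus of the cation and return a 4-methoxy isomer. The fallback sets out from 9 and returns to the route at 12. Reduction as in step 6 followed by aqueous HCl gives methyl semisquarate F7 by the known hydrolytic transposition. Its ketone-type carbonyl, the one not deactivated by vinylogous ester conjugation, is then ketalized selectively (MeOSiMe3, TMSOTf cat., CH2Cl2, −78 °C) to give 12.

**Further compounds**
F1 | step 10 | 3-[3-(4-chloro-2-methoxy-3-oxocyclobut-1-enyloxy)-4-methoxyphenyl]-N-methoxy-N-methylpropanamide, racemic | COc1ccc(CCC(=O)N(C)OC)cc1OC1=C(OC)C(=O)C1Cl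
F2 | step 10 | (E)-tributyl(hexa-1,5-dien-1-yl)stannane | C=CCC/C=C/[Sn](CCCC)(CCCC)CCCC
F3 | step 10 | 3-{3-[4-(but-3-enyl)-3-hydroxy-2-methoxyphenoxy]-4-methoxyphenyl}-N-methoxy-N-methylpropanamide | COc1ccc(CCC(=O)N(C)OC)cc1Oc1ccc(CCC=C)c(O)c1OC
F4 | step 10 | 5-{3-[4-(but-3-enyl)-3-hydroxy-2-methoxyphenoxy]-4-methoxyphenyl}pent-1-en-3-one | COc1ccc(CCC(=O)C=C)cc1Oc1ccc(CCC=C)c(O)c1OC
F5 | step 10 | (E)-enone analogue of juglanin A with a C=C bond between the two chain carbons next to the ketone on the ring B side | COc1ccc2cc1Oc1ccc(c(O)c1OC)CC/C=C/C(=O)CC2
F6 | step 9 | (E)-1-[3-(4,4-dimethoxy-3-oxocyclobut-1-enyloxy)-4-methoxyphenyl]-9-(tributylstannyl)non-8-en-3-one | COc1ccc(CCC(=O)CCCC/C=C/[Sn](CCCC)(CCCC)CCCC)cc1OC1=CC(=O)C1(OC)OC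
F7 | step 6 | 3-methoxycyclobut-3-ene-1,2-dione (methyl semisquarate) | COC1=CC(=O)C1=O
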